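**Plan**

- Retrosynthesis: the aryl O–Si bond is cut first, then the three CH2OH groups go back to esters (one global reduction) and the side-chain aryl–vinyl bond is cut (Heck). The last two cuts are the aryl–C2 bond of the right-hand dihydrobenzofuran (its C2 to C5 of the central ring) and, by the same reaction, the aryl–C2 bond of the left-hand dihydrobenzofuran.
- Both aryl–C2 cuts lead to one flat building block, ethyl 5-bromo-7-methoxybenzofuran-3-carboxylate, made in one step from 5-bromo-o-vanillin and used twice.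
- Forward: benzofuran ester; Rh-catalysed dearomative conjugate arylation with a guaiacyl boronate gives the left dihydrobenzofuran; Br is exchanged for Bpin; a second arylation onto a second molecule of the benzofuran ester joins the halves; then Heck, DIBAL-H and desilylation. No ring is built after step 1.
- Enabling feature: in the furan ring of the benzofuran ester, O1–C2=C3–CO2Et is a β-aryloxy acrylate with C2 as β-carbon, and the furan ring is only weakly aromatic, so an aryl–Rh species can add its aryl group to C2.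
- Stereochemistry: each C2 comes from the chiral diene–Rh catalyst (face selection at the flat C2=C3 bond); each C3 comes from base equilibration of the ester to the trans isomer; the hydride reduction leaves both untouched.

Key step: step 5

Remark on the chemistry: the sense of induction of the diene ligand on this new acceptor class cannot be taken from a tested model. The enantiomer of Ph-bod* needed is the one that delivers the aryl group to the Si face of C2 (O1 > C3 > H) and so gives 2R. It is chosen by trial in step 3 and used again in step 5.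

**Route**

Step 1
Reactants: 1 5-bromo-2-hydroxy-3-methoxybenzaldehyde; 2 ethyl diazoacetate
Product: 4 ethyl 5-bromo-7-methoxy-1-benzofuran-3-carboxylate, via hemiacetal ester 3 (not isolated)
Conditions: 2 (1.6 equiv), HBF4·OEt2 (10 mol %), CH2Cl2, rt; then conc. H2SO4, rt
Reagents that add atoms: none
Why: Acid-catalysed addition of the diazo ester to the aldehyde with 1,2-aryl shift and loss of N2 (Roskamp-type homologation) gives, after closure of the ortho phenol on the new formyl group, hemiacetal 3, which H2SO4 dehydrates to the aromatic benzofuran-3-carboxylate; no stereocenter is formed.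

Step 2
Reactants: 5 2-methoxy-4-(4,4,5,5-tetramethyl-1,3,2-dioxaborolan-2-yl)phenol
Product: 6 triisopropyl[2-methoxy-4-(4,4,5,5-tetramethyl-1,3,2-dioxaborolan-2-yl)phenoxy]silane
Conditions: TIPSCl (1.2 equiv), imidazole (2.5 equiv), DMF, rt
Reagents that add atoms: triisopropylsilyl chloride, CC(C)[Si](Cl)(C(C)C)C(C)C
Why: Imidazole-assisted silylation of a phenol leaves the pinacol boronate alone, and the TIPS ether blocks phenoxide-driven quinone methide opening of the later 2-aryl dihydrofuran rings while resisting the mild bases used up to step 8.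

Step 3
Reactants: 6 triisopropyl[2-methoxy-4-(4,4,5,5-tetramethyl-1,3,2-dioxaborolan-2-yl)phenoxy]silane; 4 ethyl 5-bromo-7-methoxy-1-benzofuran-3-carboxylate
Product: 8 ethyl (2R,3R)-5-bromo-7-methoxy-2-{3-methoxy-4-[(triisopropylsilyl)oxy]phenyl}-2,3-dihydro-1-benzofuran-3-carboxylate, via cis ester 7 (not isolated)
Conditions: 6 (2 equiv), [RhCl(C2H4)2]2 (2.5 mol %), Ph-bod* (5.5 mol %, enantiomer giving the 2R ester), K3PO4 (1 equiv), dioxane/H2O 10:1, 60 °C; then DBU (0.2 equiv), PhMe, rt
Reagents that add atoms: none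
Why: Proposed new method: the aryl–Rh(I) species formed by transmetalation from 6 should insert the C2=C3 bond of 4, a β-aryloxy acrylate only weakly held by the aromaticity of the furan ring, placing the aryl group on C2 (β to the ester, α to O1) and giving a rhodium enolate that water protonates, so that the chiral diene selects the C2 face (2R) and DBU then equilibrates the C3 ester from the cis isomer 7 to the more stable trans position (3R); the closest known reaction type is the Hayashi–Miyaura asymmetric 1,4-addition of arylboron reagents to enoates, coumarins and chromones, extended here to a dearomative case.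

Step 4
Reactants: 8 ethyl (2R,3R)-5-bromo-7-methoxy-2-{3-methoxy-4-[(triisopropylsilyl)oxy]phenyl}-2,3-dihydro-1-benzofuran-3-carboxylate
Product: 9 ethyl (2R,3R)-7-methoxy-2-{3-methoxy-4-[(triisopropylsilyl)oxy]phenyl}-5-(4,4,5,5-tetramethyl-1,3,2-dioxaborolan-2-yl)-2,3-dihydro-1-benzofuran-3-carboxylate
Conditions: B2pin2 (1.3 equiv), Pd(dppf)Cl2 (5 mol %), KOAc (3 equiv), dioxane, 85 °C
Reagents that add atoms: bis(pinacolato)diboron, CC1(C)OB(OC1(C)C)B1OC(C)(C)C(C)(C)O1
Why: Miyaura borylation of an aryl bromide under Pd(0)/KOAc tolerates the ester, the silyl ether and the benzylic C2–O bond, and the weak base leaves the thermodynamically placed trans stereocenters as they are.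

Step 5
Reactants: 9 ethyl (2R,3R)-7-methoxy-2-{3-methoxy-4-[(triisopropylsilyl)oxy]phenyl}-5-(4,4,5,5-tetramethyl-1,3,2-dioxaborolan-2-yl)-2,3-dihydro-1-benzofuran-3-carboxylate; 4 ethyl 5-bromo-7-methoxy-1-benzofuran-3-carboxylate
Product: 11 ethyl (2R,3R)-5-bromo-2-[(2R,3R)-3-(ethoxycarbonyl)-7-methoxy-2-{3-methoxy-4-[(triisopropylsilyl)oxy]phenyl}-2,3-dihydro-1-benzofuran-5-yl]-7-methoxy-2,3-dihydro-1-benzofuran-3-carboxylate, via cis diester 10 (not isolated)
Conditions: 4 (3 equiv), [RhCl(C2H4)2]2 (5 mol %), Ph-bod* (11 mol %, enantiomer giving R at the new C2), K3PO4 (1 equiv), dioxane/H2O 10:1, 60 °C; then DBU (0.2 equiv), PhMe, rt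
Reagents that add atoms: none
Why: Proposed new method: the aryl–Rh(I)(diene) species made by transmetalation from boronate 9 should add syn across the C2=C3 bond of a second molecule of 4 (aryl to C2, Rh to C3 as an oxa-π-allyl enolate) and water then protonates the enolate and returns Rh–OH; the closest known reaction type is the Hayashi–Miyaura asymmetric conjugate arylation of enoates, coumarins and chromones, and the only new element is that the acceptor alkene is the weakly aromatic furan C2=C3 bond of a benzofuran-3-carboxylate (O1–C2=C3–C=O, a β-aryloxy acrylate). No ring is closed: the dihydrofuran ring of the right-hand unit is already present as the furan ring and is only dearomatised. The new C2 centre (R) is set by the chiral diene, which selects the face of the flat acceptor while the stereocenters of 9 sit too far from boron to interfere, and the new C3 centre (R at the ester level, S after reduction) is set by DBU equilibration of the enolisable ester from the cis isomer 10 to the trans isomer. The step needs regioselectivity (aryl to C2, secured because the ester polarisation and the ring oxygen both direct the aryl group there), insertion in preference to protodeboronation (secured by an excess of the cheap acceptor 4 with the valuable boronate as limiting partner and by an electron-rich aryl–Rh) and an untouched C5–Br (Rh(I) does not add oxidatively to aryl bromides under these conditions). Ring opening of the rhodium enolate by loss of the O1 aryloxide is disfavoured because the C2–O1 bond lies in the ring plane, orthogonal to the enolate π system (the reverse of a 5-endo-trig closure).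

Step 6
Reactants: 11 ethyl (2R,3R)-5-bromo-2-[(2R,3R)-3-(ethoxycarbonyl)-7-methoxy-2-{3-methoxy-4-[(triisopropylsilyl)oxy]phenyl}-2,3-dihydro-1-benzofuran-5-yl]-7-methoxy-2,3-dihydro-1-benzofuran-3-carboxylate; 12 ethyl acrylate
Product: 13 ethyl (2R,3R)-5-[(E)-3-ethoxy-3-oxoprop-1-en-1-yl]-2-[(2R,3R)-3-(ethoxycarbonyl)-7-methoxy-2-{3-methoxy-4-[(triisopropylsilyl)oxy]phenyl}-2,3-dihydro-1-benzofuran-5-yl]-7-methoxy-2,3-dihydro-1-benzofuran-3-carboxylate
Conditions: 12 (2 equiv), Pd2(dba)3 (2.5 mol %), P(t-Bu)3·HBF4 (10 mol %), Cy2NMe (1.5 equiv), dioxane, 70 °C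
Reagents that add atoms: none
Why: Mizoroki–Heck reaction of the aryl bromide with an acrylate gives the E-cinnamate by syn insertion and syn β-hydride elimination, Pd/P(t-Bu)3 activating the electron-rich bromide at moderate temperature while the hindered amine base does not disturb the trans esters.

Step 7
Reactants: 13 ethyl (2R,3R)-5-[(E)-3-ethoxy-3-oxoprop-1-en-1-yl]-2-[(2R,3R)-3-(ethoxycarbonyl)-7-methoxy-2-{3-methoxy-4-[(triisopropylsilyl)oxy]phenyl}-2,3-dihydro-1-benzofuran-5-yl]-7-methoxy-2,3-dihydro-1-benzofuran-3-carboxylate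
Product: 14 (E)-3-[(2R,3S)-3-(hydroxymethyl)-2-[(2R,3S)-3-(hydroxymethyl)-7-methoxy-2-{3-methoxy-4-[(triisopropylsilyl)oxy]phenyl}-2,3-dihydro-1-benzofuran-5-yl]-7-methoxy-2,3-dihydro-1-benzofuran-5-yl]prop-2-en-1-ol
Conditions: DIBAL-H (10 equiv), CH2Cl2, −78 → 0 °C; aq. Rochelle salt
Reagents that add atoms: none
Why: DIBAL-H reduces the two saturated esters to primary alcohols and the cinnamate by 1,2-addition to the E-allylic alcohol in one operation, a reduction with precedent in dihydrobenzofuran neolignan diesters, and hydride touches neither the stereocenters (C3 changes from R to S by priority only) nor the aryl silyl ether.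

Step 8
Reactants: 14 (E)-3-[(2R,3S)-3-(hydroxymethyl)-2-[(2R,3S)-3-(hydroxymethyl)-7-methoxy-2-{3-methoxy-4-[(triisopropylsilyl)oxy]phenyl}-2,3-dihydro-1-benzofuran-5-yl]-7-methoxy-2,3-dihydro-1-benzofuran-5-yl]prop-2-en-1-ol
Product: 15 4-[(2R,3S)-3-(hydroxymethyl)-5-[(2R,3S)-3-(hydroxymethyl)-5-[(E)-3-hydroxyprop-1-en-1-yl]-7-methoxy-2,3-dihydro-1-benzofuran-2-yl]-7-methoxy-2,3-dihydro-1-benzofuran-2-yl]-2-methoxyphenol
Conditions: TBAF (1.2 equiv), AcOH (1.2 equiv), THF, 0 °C
Reagents that add atoms: none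
Why: Fluoride cleaves the aryl silyl ether through Si–F bond formation, and the acetic acid buffer keeps the freed phenol from standing as a phenoxide that could open the neighbouring dihydrofuran ring through a quinone methide.

**Compound list**

1 | 5-bromo-2-hydroxy-3-methoxybenzaldehyde | COc1cc(Br)cc(C=O)c1O | starting material
2 | ethyl diazoacetate | CCOC(=O)C=[N+]=[N-] | starting material
3 | ethyl 5-bromo-2-hydroxy-7-methoxy-2,3-dihydro-1-benzofuran-3-carboxylate (hemiacetal, mixture of stereoisomers) | CCOC(=O)C1C(O)Oc2c(OC)cc(Br)cc12 | intermediate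
4 | ethyl 5-bromo-7-methoxy-1-benzofuran-3-carboxylate | CCOC(=O)c1coc2c(OC)cc(Br)cc12 | intermediate
5 | 2-methoxy-4-(4,4,5,5-tetramethyl-1,3,2-dioxaborolan-2-yl)phenol | COc1cc(ccc1O)B1OC(C)(C)C(C)(C)O1 | starting material
6 | triisopropyl[2-methoxy-4-(4,4,5,5-tetramethyl-1,3,2-dioxaborolan-2-yl)phenoxy]silane | COc1cc(ccc1O[Si](C(C)C)(C(C)C)C(C)C)B1OC(C)(C)C(C)(C)O1 | intermediate
7 | ethyl (2R,3S)-5-bromo-7-methoxy-2-{3-methoxy-4-[(triisopropylsilyl)oxy]phenyl}-2,3-dihydro-1-benzofuran-3-carboxylate (cis) | COc1cc([C@@H]2Oc3c(OC)cc(Br)cc3[C@@H]2C(=O)OCC)ccc1O[Si](C(C)C)(C(C)C)C(C)C | intermediate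
8 | ethyl (2R,3R)-5-bromo-7-methoxy-2-{3-methoxy-4-[(triisopropylsilyl)oxy]phenyl}-2,3-dihydro-1-benzofuran-3-carboxylate (trans) | COc1cc([C@@H]2Oc3c(OC)cc(Br)cc3[C@H]2C(=O)OCC)ccc1O[Si](C(C)C)(C(C)C)C(C)C | intermediate
9 | ethyl (2R,3R)-7-methoxy-2-{3-methoxy-4-[(triisopropylsilyl)oxy]phenyl}-5-(4,4,5,5-tetramethyl-1,3,2-dioxaborolan-2-yl)-2,3-dihydro-1-benzofuran-3-carboxylate | COc1cc([C@@H]2Oc3c(OC)cc(B4OC(C)(C)C(C)(C)O4)cc3[C@H]2C(=O)OCC)ccc1O[Si](C(C)C)(C(C)C)C(C)C | intermediate
10 | ethyl (2R,3S)-5-bromo-2-[(2R,3R)-3-(ethoxycarbonyl)-7-methoxy-2-{3-methoxy-4-[(triisopropylsilyl)oxy]phenyl}-2,3-dihydro-1-benzofuran-5-yl]-7-methoxy-2,3-dihydro-1-benzofuran-3-carboxylate (new ring cis) | COc1cc([C@@H]2Oc3c(OC)cc([C@@H]4Oc5c(OC)cc(Br)cc5[C@@H]4C(=O)OCC)cc3[C@H]2C(=O)OCC)ccc1O[Si](C(C)C)(C(C)C)C(C)C | intermediate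
11 | ethyl (2R,3R)-5-bromo-2-[(2R,3R)-3-(ethoxycarbonyl)-7-methoxy-2-{3-methoxy-4-[(triisopropylsilyl)oxy]phenyl}-2,3-dihydro-1-benzofuran-5-yl]-7-methoxy-2,3-dihydro-1-benzofuran-3-carboxylate | COc1cc([C@@H]2Oc3c(OC)cc([C@@H]4Oc5c(OC)cc(Br)cc5[C@H]4C(=O)OCC)cc3[C@H]2C(=O)OCC)ccc1O[Si](C(C)C)(C(C)C)C(C)C | intermediate
12 | ethyl acrylate | C=CC(=O)OCC | starting material
13 | ethyl (2R,3R)-5-[(E)-3-ethoxy-3-oxoprop-1-en-1-yl]-2-[(2R,3R)-3-(ethoxycarbonyl)-7-methoxy-2-{3-methoxy-4-[(triisopropylsilyl)oxy]phenyl}-2,3-dihydro-1-benzofuran-5-yl]-7-methoxy-2,3-dihydro-1-benzofuran-3-carboxylate | COc1cc([C@@H]2Oc3c(OC)cc([C@@H]4Oc5c(OC)cc(/C=C/C(=O)OCC)cc5[C@H]4C(=O)OCC)cc3[C@H]2C(=O)OCC)ccc1O[Si](C(C)C)(C(C)C)C(C)C | intermediate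
14 | (E)-3-[(2R,3S)-3-(hydroxymethyl)-2-[(2R,3S)-3-(hydroxymethyl)-7-methoxy-2-{3-methoxy-4-[(triisopropylsilyl)oxy]phenyl}-2,3-dihydro-1-benzofuran-5-yl]-7-methoxy-2,3-dihydro-1-benzofuran-5-yl]prop-2-en-1-ol | COc1cc([C@@H]2Oc3c(OC)cc([C@@H]4Oc5c(OC)cc(/C=C/CO)cc5[C@H]4CO)cc3[C@H]2CO)ccc1O[Si](C(C)C)(C(C)C)C(C)C | intermediate
15 | 4-[(2R,3S)-3-(hydroxymethyl)-5-[(2R,3S)-3-(hydroxymethyl)-5-[(E)-3-hydroxyprop-1-en-1-yl]-7-methoxy-2,3-dihydro-1-benzofuran-2-yl]-7-methoxy-2,3-dihydro-1-benzofuran-2-yl]-2-methoxyphenol | COc1cc([C@@H]2Oc3c(OC)cc([C@@H]4Oc5c(OC)cc(/C=C/CO)cc5[C@H]4CO)cc3[C@H]2CO)ccc1O | target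

Total step count: 8. Longest linear sequence: 7 steps (steps 1, 3, 4, 5, 6, 7, 8).

**Steps most likely to fail**

1. Step 5 (Proposed new method). Insertion of the aryl–rhodium species into the aromatic C2=C3 bond may be slower than protodeboronation of the valuable boronate, or face selection may be poor with the large aryl partner. The fallback uses known chemistry, sets out from 9 and 4 and comes back to the route at 14. Compound 4 is magnesiated at C2 (TMPMgCl·LiCl, THF, −40 °C) and quenched with 1,2-dibromotetrachloroethane to give ethyl 2,5-dibromo-7-methoxy-1-benzofuran-3-carboxylate F1. Suzuki–Miyaura coupling of 9 with F1 at the more reactive C2–Br (Pd(PPh3)4, K2CO3, toluene/EtOH/H2O, 70 °C) forms the same aryl–C2 bond on the aromatic ring and gives the 2-arylbenzofuran diester F2. Dissolving-metal conjugate reduction (Mg, MeOH/THF, 0 °C) should then reduce the furan C2=C3 bond to the trans dihydrobenzofuran and exchange both ethyl esters for methyl esters. This reduction has no facial control, so the wanted trans dimethyl ester F3 has to be separated by chromatography from its diastereomer with the (2S,3S) new ring F4. F3 is taken through the conditions of step 6 to the cinnamate F5 and through those of step 7, which gives 14.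

2. Step 3 (Proposed new method). The same low reactivity of the aromatic acceptor may let protodeboronation win, or the enantioselectivity may be insufficient, and it cannot be raised later. The fallback uses known chemistry, sets out from 6 and 4 (through the bromide F1 described above) and comes back at 8. Suzuki–Miyaura coupling of 6 with F1 at C2 gives ethyl 5-bromo-7-methoxy-2-{3-methoxy-4-[(triisopropylsilyl)oxy]phenyl}-1-benzofuran-3-carboxylate F6. Mg/MeOH reduction should give the racemic trans methyl ester, which is resolved by preparative chromatography on a chiral stationary phase into the (2R,3R) methyl ester F7 and its enantiomer F8. Titanate-mediated transesterification of F7 (Ti(OEt)4, EtOH, reflux) returns 8.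

3. Step 7. With three esters to reduce at once, conjugate hydride delivery to the cinnamate or stalling at an aldehyde stage (with base-type ring opening of the α-aryl aldehyde) may erode the material. The fallback sets out from 11 and comes back at 15, and installs the side chain already at the alcohol oxidation level. Suzuki–Miyaura coupling of 11 with commercial (E)-tert-butyldimethyl{[3-(4,4,5,5-tetramethyl-1,3,2-dioxaborolan-2-yl)prop-2-en-1-yl]oxy}silane (Pd(dppf)Cl2, K3PO4, dioxane/H2O, 80 °C) gives the bis-silyl diester F9. The two saturated esters are reduced with LiBH4 (THF/MeOH, 0 °C to rt) to the diol F10, and TBAF/AcOH in THF removes both silyl groups to give 15.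

**Further compounds**

F1 | step 5 | ethyl 2,5-dibromo-7-methoxy-1-benzofuran-3-carboxylate | CCOC(=O)c1c(Br)oc2c(OC)cc(Br)cc12
F2 | step 5 | ethyl 5-bromo-2-[(2R,3R)-3-(ethoxycarbonyl)-7-methoxy-2-{3-methoxy-4-[(triisopropylsilyl)oxy]phenyl}-2,3-dihydro-1-benzofuran-5-yl]-7-methoxy-1-benzofuran-3-carboxylate | COc1cc([C@@H]2Oc3c(OC)cc(-c4oc5c(OC)cc(Br)cc5c4C(=O)OCC)cc3[C@H]2C(=O)OCC)ccc1O[Si](C(C)C)(C(C)C)C(C)C
F3 | step 5 | methyl (2R,3R)-5-bromo-7-methoxy-2-[(2R,3R)-7-methoxy-3-(methoxycarbonyl)-2-{3-methoxy-4-[(triisopropylsilyl)oxy]phenyl}-2,3-dihydro-1-benzofuran-5-yl]-2,3-dihydro-1-benzofuran-3-carboxylate | COc1cc([C@@H]2Oc3c(OC)cc([C@@H]4Oc5c(OC)cc(Br)cc5[C@H]4C(=O)OC)cc3[C@H]2C(=O)OC)ccc1O[Si](C(C)C)(C(C)C)C(C)C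
F4 | step 5 | methyl (2S,3S)-5-bromo-7-methoxy-2-[(2R,3R)-7-methoxy-3-(methoxycarbonyl)-2-{3-methoxy-4-[(triisopropylsilyl)oxy]phenyl}-2,3-dihydro-1-benzofuran-5-yl]-2,3-dihydro-1-benzofuran-3-carboxylate | COc1cc([C@@H]2Oc3c(OC)cc([C@H]4Oc5c(OC)cc(Br)cc5[C@@H]4C(=O)OC)cc3[C@H]2C(=O)OC)ccc1O[Si](C(C)C)(C(C)C)C(C)C
F5 | step 5 | methyl (2R,3R)-5-[(E)-3-ethoxy-3-oxoprop-1-en-1-yl]-7-methoxy-2-[(2R,3R)-7-methoxy-3-(methoxycarbonyl)-2-{3-methoxy-4-[(triisopropylsilyl)oxy]phenyl}-2,3-dihydro-1-benzofuran-5-yl]-2,3-dihydro-1-benzofuran-3-carboxylate | COc1cc([C@@H]2Oc3c(OC)cc([C@@H]4Oc5c(OC)cc(/C=C/C(=O)OCC)cc5[C@H]4C(=O)OC)cc3[C@H]2C(=O)OC)ccc1O[Si](C(C)C)(C(C)C)C(C)C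
F6 | step 3 | ethyl 5-bromo-7-methoxy-2-{3-methoxy-4-[(triisopropylsilyl)oxy]phenyl}-1-benzofuran-3-carboxylate | CCOC(=O)c1c(-c2ccc(O[Si](C(C)C)(C(C)C)C(C)C)c(OC)c2)oc2c(OC)cc(Br)cc12
F7 | step 3 | methyl (2R,3R)-5-bromo-7-methoxy-2-{3-methoxy-4-[(triisopropylsilyl)oxy]phenyl}-2,3-dihydro-1-benzofuran-3-carboxylate | COc1cc([C@@H]2Oc3c(OC)cc(Br)cc3[C@H]2C(=O)OC)ccc1O[Si](C(C)C)(C(C)C)C(C)C
F8 | step 3 | methyl (2S,3S)-5-bromo-7-methoxy-2-{3-methoxy-4-[(triisopropylsilyl)oxy]phenyl}-2,3-dihydro-1-benzofuran-3-carboxylate | COc1cc([C@H]2Oc3c(OC)cc(Br)cc3[C@@H]2C(=O)OC)ccc1O[Si](C(C)C)(C(C)C)C(C)C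
F9 | step 7 | ethyl (2R,3R)-5-[(E)-3-{[tert-butyl(dimethyl)silyl]oxy}prop-1-en-1-yl]-2-[(2R,3R)-3-(ethoxycarbonyl)-7-methoxy-2-{3-methoxy-4-[(triisopropylsilyl)oxy]phenyl}-2,3-dihydro-1-benzofuran-5-yl]-7-methoxy-2,3-dihydro-1-benzofuran-3-carboxylate | COc1cc([C@@H]2Oc3c(OC)cc([C@@H]4Oc5c(OC)cc(/C=C/CO[Si](C)(C)C(C)(C)C)cc5[C@H]4C(=O)OCC)cc3[C@H]2C(=O)OCC)ccc1O[Si](C(C)C)(C(C)C)C(C)C
F10 | step 7 | [(2R,3S)-5-[(2R,3S)-5-[(E)-3-{[tert-butyl(dimethyl)silyl]oxy}prop-1-en-1-yl]-3-(hydroxymethyl)-7-methoxy-2,3-dihydro-1-benzofuran-2-yl]-7-methoxy-2-{3-methoxy-4-[(triisopropylsilyl)oxy]phenyl}-2,3-dihydro-1-benzofuran-3-yl]methanol | COc1cc([C@@H]2Oc3c(OC)cc([C@@H]4Oc5c(OC)cc(/C=C/CO[Si](C)(C)C(C)(C)C)cc5[C@H]4CO)cc3[C@H]2CO)ccc1O[Si](C(C)C)(C(C)C)C(C)C
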